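## Retrosynthetic overview
1. Hippolide F ⇒ a trans-4-(silyloxymethyl)-5-alkyl-γ-butyrolactone carrying the protected C5–C20 chain. The forward operations are C2=C3 selenoxide dehydrogenation, PMB removal and desilylation.
2. The key C3–C4 bond comes from an Evans syn boron aldol. It joins the N-(3-methoxycarbonylpropanoyl) derivative of (S)-4-benzyloxazolidin-2-one (C1–C3, C25) to the C21 β,γ-unsaturated aldehyde (C4–C20, C24) and sets C4 as R.
3. Ring order: the single ring (γ-lactone) closes right after the aldol, when the C4 oxygen attacks the C1 ester. It becomes the butenolide only near the end.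
4. Aldehyde ⇒ Z-selective Wittig (C6=C7) of an α-PMBO ketone with a three-carbon ylide. Ketone ⇒ acetoacetic ester alkylation and decarboxylation (C8–C9).
5. Allylic bromide ⇒ (2E,6E)-farnesol, by SeO2 oxidation of the terminal E-methyl group (C20).

Assumption: the [C@H] centre of the target is read as R, and isomerically pure (2E,6E)-farnesol is purchased.

Conventions:
- Numbering: C1 = lactone C=O, C2 = ring =CH, C3 = ring carbon bearing C25H2OH, C4 = ring CH–O. C5–C20 is the chain, with C20 the terminal CH2OH. C24 is the CH2OH on C7.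
- R* = (2Z,6E,10E,14E)-16-(tert-butyldiphenylsilyloxy)-3-[(4-methoxybenzyloxy)methyl]-7,11,15-trimethylhexadeca-2,6,10,14-tetraen-1-yl.

## Route

Step 1
Reactants: 1 (2E,6E)-farnesol
Product: 2 (2E,6E)-farnesyl acetate
Conditions: Ac2O, cat. DMAP, pyridine, 0 °C to rt
Reagents that add atoms: acetic anhydride CC(=O)OC(C)=O
Why: O-acylation masks the future C9 hydroxyl and electronically deactivates the adjacent olefin toward the next oxidation.

Step 2
Reactants: 2 (2E,6E)-farnesyl acetate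
Product: 3 (2E,6E,10E)-12-hydroxyfarnesyl acetate
Conditions: SeO2 (0.1 equiv), t-BuOOH (3 equiv), salicylic acid (0.1 equiv), CH2Cl2, 0 °C to rt; stopped at about 60% conversion, 2 recycled
Reagents that add atoms: tert-butyl hydroperoxide CC(C)(C)OO (net oxygen source); selenium dioxide O=[Se]=O (carries the oxygen to carbon)
Why: Riley allylic oxidation (ene reaction then [2,3]-shift) attacks the most electron-rich terminal isopropylidene group and delivers only the E-allylic alcohol.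

Step 3
Reactants: 3 (2E,6E,10E)-12-hydroxyfarnesyl acetate
Product: 4 (2E,6E,10E)-12-(tert-butyldiphenylsilyloxy)farnesyl acetate
Conditions: TBDPSCl, imidazole, DMF, 0 °C to rt
Reagents that add atoms: tert-butyldiphenylsilyl chloride CC(C)(C)[Si](Cl)(c1ccccc1)c1ccccc1
Why: Silyl ether formation at the only free hydroxyl gives a C20 protecting group that survives base, mild acid, DDQ and enolate chemistry.

Step 4
Reactants: 4 (2E,6E,10E)-12-(tert-butyldiphenylsilyloxy)farnesyl acetate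
Product: 5 (2E,6E,10E)-12-(tert-butyldiphenylsilyloxy)-3,7,11-trimethyldodeca-2,6,10-trien-1-ol
Conditions: K2CO3 (0.2 equiv), MeOH, 0 °C to rt
Reagents that add atoms: none
Why: Base-catalysed transesterification removes the acetate and leaves the silyl ether untouched.

Step 5
Reactants: 5 (2E,6E,10E)-12-(tert-butyldiphenylsilyloxy)-3,7,11-trimethyldodeca-2,6,10-trien-1-ol
Product: 6 (2E,6E,10E)-12-bromo-2,6,10-trimethyldodeca-2,6,10-trienyl tert-butyldiphenylsilyl ether
Conditions: CBr4, PPh3, CH2Cl2, −20 to 0 °C; short silica plug, used directly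
Reagents that add atoms: carbon tetrabromide BrC(Br)(Br)Br
Why: The Appel reaction converts the primary allylic alcohol by SN2 under neutral conditions, without allylic shift or E/Z loss.

Step 6
Reactants: 7 ethyl 4-chloro-3-oxobutanoate
Product: 8 ethyl 4-(4-methoxybenzyloxy)-3-oxobutanoate
Conditions: NaH (2.2 equiv), 4-methoxybenzyl alcohol (1.05 equiv), THF, 0 °C to rt; dilute aq. HCl
Reagents that add atoms: 4-methoxybenzyl alcohol COc1ccc(CO)cc1
Why: In this Williamson ether synthesis the alkoxide displaces the activated primary chloride next to the ketone, while the extra base keeps the acidic C2 position out of play.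

Step 7
Reactants: 8 ethyl 4-(4-methoxybenzyloxy)-3-oxobutanoate; 6 allylic bromide
Product: 10 ethyl (4E,8E,12E)-14-(tert-butyldiphenylsilyloxy)-2-[(4-methoxybenzyloxy)acetyl]-5,9,13-trimethyltetradeca-4,8,12-trienoate (racemic at C2), via sodium enolate 9 (not isolated)
Conditions: NaH (1.05 equiv), THF, 0 °C; then 6, 0 °C to rt
Reagents that add atoms: none
Why: In this acetoacetic ester alkylation the soft stabilised enolate attacks the primary allylic bromide by SN2 at carbon to form C8–C9, and the new racemic centre is erased in the next step.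

Step 8
Reactants: 10 alkylated β-keto ester
Product: 12 (5E,9E,13E)-15-(tert-butyldiphenylsilyloxy)-1-(4-methoxybenzyloxy)-6,10,14-trimethylpentadeca-5,9,13-trien-2-one, via β-keto acid 11 (not isolated)
Conditions: LiOH, THF/MeOH/H2O, rt; dilute aq. HCl to pH 4; toluene, 60 °C
Reagents that add atoms: none
Why: Saponification followed by thermal β-keto acid decarboxylation (ketonic cleavage) runs under conditions that PMB and TBDPS ethers routinely survive.

Step 9
Reactants: 13 (3-bromopropoxy)(tert-butyl)dimethylsilane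
Product: 14 [3-(tert-butyldimethylsilyloxy)propyl]triphenylphosphonium bromide
Conditions: PPh3, MeCN, reflux, 36 h
Reagents that add atoms: triphenylphosphine c1ccc(cc1)P(c1ccccc1)c1ccccc1
Why: SN2 quaternisation of PPh3 by an unhindered primary bromide gives the crystalline salt.

Step 10
Reactants: 14 phosphonium bromide (1.6 equiv); 12 α-PMBO ketone
Product: 16 (3Z,7E,11E,15E)-1-(tert-butyldimethylsilyloxy)-17-(tert-butyldiphenylsilyloxy)-4-[(4-methoxybenzyloxy)methyl]-8,12,16-trimethylheptadeca-3,7,11,15-tetraene, via ylide 15 (not isolated)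
Conditions: KN(SiMe3)2, THF, 0 °C; then 12, THF/HMPA 10:1, −78 °C to rt
Reagents that add atoms: none
Why: In a lithium-free Wittig olefination under kinetic control, an unstabilised ylide adds to an α-alkoxy ketone with its alkyl chain cis to the alkoxymethyl group, which gives the required 6Z geometry (C24 cis to C5).

Step 11
Reactants: 16 bis-silyl ether
Product: 17 (3Z,7E,11E,15E)-17-(tert-butyldiphenylsilyloxy)-4-[(4-methoxybenzyloxy)methyl]-8,12,16-trimethylheptadeca-3,7,11,15-tetraen-1-ol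
Conditions: camphorsulfonic acid (0.1 equiv), MeOH/CH2Cl2 1:1, 0 °C, 1 h; minor 3E isomer removed by chromatography
Reagents that add atoms: none
Why: Acid-catalysed methanolysis cleaves the primary TBS ether far faster than the bulkier TBDPS ether and does not touch the PMB ether.

Step 12
Reactants: 17 homoallylic alcohol
Product: 18 (3Z,7E,11E,15E)-17-(tert-butyldiphenylsilyloxy)-4-[(4-methoxybenzyloxy)methyl]-8,12,16-trimethylheptadeca-3,7,11,15-tetraenal
Conditions: Dess–Martin periodinane, NaHCO3, CH2Cl2, 0 °C, 45 min; filtered, concentrated cold, used at once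
Reagents that add atoms: none
Why: Buffered Dess–Martin oxidation is amine-free and nearly neutral, so the β,γ-unsaturated aldehyde forms without migration of the C6=C7 bond into conjugation.

Step 13
Reactants: 19 (S)-4-benzyloxazolidin-2-one; 20 methyl 4-chloro-4-oxobutanoate
Product: 22 methyl 4-[(S)-4-benzyl-2-oxooxazolidin-3-yl]-4-oxobutanoate, via N-lithio oxazolidinone 21 (not isolated)
Conditions: n-BuLi, THF, −78 °C; then 20, −78 to 0 °C
Reagents that add atoms: none
Why: In this N-acylation of the lithiated auxiliary, the acid chloride reacts much faster than the methyl ester.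

Step 14 (key step)
Reactants: 22 succinyl imide (1.3 equiv); 18 aldehyde
Product: 26 (S)-4-benzyl-3-{[(2R,3S)-5-oxo-2-R*-tetrahydrofuran-3-yl]carbonyl}oxazolidin-2-one, via boron enolate 23 (not isolated), via boron aldolate 24 (not isolated), via hydroxy ester 25 (not isolated)
Conditions: Bu2BOTf (1.1 equiv per 22), iPr2NEt (1.15 equiv per 22), CH2Cl2, −78 to 0 °C; 18, −78 °C then 0 °C; pH 7 buffer, MeOH, 30% H2O2, 0 °C; PPTS (0.1 equiv), toluene, 40 °C
Reagents that add atoms: none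
Why: In the Evans syn aldol the Z-boron enolate reacts through a Zimmerman–Traxler chair on the face away from the benzyl group, setting C4 as R (and C3 as S, erased later), after which the C4 oxygen closes on the methyl ester to form the only ring as the trans lactone.

Step 15
Reactants: 26 lactone imide
Product: 28 (2R,3S)-5-oxo-2-R*-tetrahydrofuran-3-carboxylic acid, via peroxy acid 27 (not isolated)
Conditions: LiOH, 30% H2O2, THF/H2O 3:1, 0 °C; Na2SO3; dilute aq. HCl to pH 3
Reagents that add atoms: hydrogen peroxide OO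
Why: In hydroperoxide-mediated imide cleavage the small, highly nucleophilic HOO− attacks the exocyclic carbonyl selectively, the auxiliary is released intact, and any opened lactone recloses on acidification.

Step 16
Reactants: 28 lactone acid
Product: 30 (4R,5R)-4-(hydroxymethyl)-5-R*-dihydrofuran-2(3H)-one, via mixed anhydride 29 (not isolated)
Conditions: i-BuOCOCl, N-methylmorpholine, THF, −15 °C; then NaBH4, H2O, −15 to 0 °C, 20 min
Reagents that add atoms: none
Why: Mixed-anhydride activation followed by borohydride reduction converts only the activated carboxyl into CH2OH, sparing the lactone and, unlike borane, all four olefins.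

Step 17
Reactants: 30 hydroxymethyl lactone
Product: 31 (4R,5R)-4-[(tert-butyldimethylsilyloxy)methyl]-5-R*-dihydrofuran-2(3H)-one
Conditions: TBSCl, imidazole, CH2Cl2, 0 °C, carried out directly after step 16
Reagents that add atoms: tert-butyldimethylsilyl chloride CC(C)(C)[Si](C)(C)Cl
Why: Prompt silylation of the primary alcohol blocks translactonisation onto C25 and removes the acidic proton before enolate chemistry.

Step 18
Reactants: 31 silyl-protected lactone
Product: 33 (3S,4R,5R)-4-[(tert-butyldimethylsilyloxy)methyl]-3-(phenylselanyl)-5-R*-dihydrofuran-2(3H)-one, via lithium enolate 32 (not isolated)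
Conditions: LiN(iPr)2 (commercial solution, 1.1 equiv), THF, −78 °C; PhSeBr (1.05 equiv) added rapidly, −78 °C, 15 min
Reagents that add atoms: phenylselenyl bromide Br[Se]c1ccccc1
Why: In this α-selenenylation of the kinetic lactone enolate only C2 can be deprotonated, and selenium enters anti to the C3 substituent, hence syn to H3 as the later elimination requires.

Step 19
Reactants: 33 α-selenide
Product: 35 (R)-4-[(tert-butyldimethylsilyloxy)methyl]-5-R*-furan-2(5H)-one, via selenoxide 34 (not isolated)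
Conditions: NaIO4 (2.5 equiv), THF/MeOH/H2O, 0 °C to rt
Reagents that add atoms: none
Why: In the selenoxide syn elimination periodate oxidises selenium but not the olefins, and the selenoxide leaves toward the only β-hydrogen (H3) at or below room temperature, giving the C2=C3 butenolide under base-free conditions that keep C4 intact.

Step 20
Reactants: 35 fully protected butenolide
Product: 36 (R)-4-[(tert-butyldimethylsilyloxy)methyl]-5-[(2Z,6E,10E,14E)-16-(tert-butyldiphenylsilyloxy)-3-(hydroxymethyl)-7,11,15-trimethylhexadeca-2,6,10,14-tetraen-1-yl]furan-2(5H)-one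
Conditions: DDQ (1.3 equiv), CH2Cl2/pH 7 buffer 10:1, 0 °C, 1 h
Reagents that add atoms: none
Why: Oxidative PMB cleavage touches only the electron-rich benzylic ether, while the silyl ethers, isolated trisubstituted olefins and the butenolide are inert at 0 °C.

Step 21
Reactants: 36 bis-silyl ether
Product: 37 hippolide F
Conditions: HF·pyridine, pyridine, THF, 0 °C to rt (plastic vessel)
Reagents that add atoms: none
Why: Fluoride-driven desilylation in a weakly acidic medium frees C20–OH and C25–OH without base, so C4 is not epimerised and the lactone does not migrate.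

## Compound list
1 | (2E,6E)-farnesol | CC(C)=CCC/C(C)=C/CC/C(C)=C/CO | starting material
2 | (2E,6E)-farnesyl acetate | CC(C)=CCC/C(C)=C/CC/C(C)=C/COC(C)=O | intermediate
3 | (2E,6E,10E)-12-hydroxyfarnesyl acetate | C/C(=C\CC/C(C)=C/CC/C(C)=C/COC(C)=O)CO | intermediate
4 | (2E,6E,10E)-12-(tert-butyldiphenylsilyloxy)farnesyl acetate | C/C(=C\CC/C(C)=C/CC/C(C)=C/COC(C)=O)CO[Si](c1ccccc1)(c1ccccc1)C(C)(C)C | intermediate
5 | (2E,6E,10E)-12-(tert-butyldiphenylsilyloxy)-3,7,11-trimethyldodeca-2,6,10-trien-1-ol | C/C(=C\CC/C(C)=C/CC/C(C)=C/CO)CO[Si](c1ccccc1)(c1ccccc1)C(C)(C)C | intermediate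
6 | (2E,6E,10E)-12-bromo-2,6,10-trimethyldodeca-2,6,10-trienyl TBDPS ether | C/C(=C\CC/C(C)=C/CC/C(C)=C/CBr)CO[Si](c1ccccc1)(c1ccccc1)C(C)(C)C | intermediate
7 | ethyl 4-chloro-3-oxobutanoate | CCOC(=O)CC(=O)CCl | starting material
8 | ethyl 4-(4-methoxybenzyloxy)-3-oxobutanoate | CCOC(=O)CC(=O)COCc1ccc(OC)cc1 | intermediate
9 | sodium enolate of 8 | [Na+].CCOC(=O)C=C([O-])COCc1ccc(OC)cc1 | intermediate (not isolated)
10 | alkylated β-keto ester (racemic at the α-carbon) | C/C(=C\CC/C(C)=C/CC/C(C)=C/CC(C(=O)OCC)C(=O)COCc1ccc(OC)cc1)CO[Si](c1ccccc1)(c1ccccc1)C(C)(C)C | intermediate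
11 | β-keto acid from 10 | C/C(=C\CC/C(C)=C/CC/C(C)=C/CC(C(=O)O)C(=O)COCc1ccc(OC)cc1)CO[Si](c1ccccc1)(c1ccccc1)C(C)(C)C | intermediate (not isolated)
12 | (5E,9E,13E)-15-(TBDPSO)-1-(PMBO)-6,10,14-trimethylpentadeca-5,9,13-trien-2-one | C/C(=C\CC/C(C)=C/CC/C(C)=C/CCC(=O)COCc1ccc(OC)cc1)CO[Si](c1ccccc1)(c1ccccc1)C(C)(C)C | intermediate
13 | (3-bromopropoxy)(tert-butyl)dimethylsilane | BrCCCO[Si](C)(C)C(C)(C)C | starting material
14 | [3-(tert-butyldimethylsilyloxy)propyl]triphenylphosphonium bromide | [Br-].CC(C)(C)[Si](C)(C)OCCC[P+](c1ccccc1)(c1ccccc1)c1ccccc1 | intermediate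
15 | [3-(tert-butyldimethylsilyloxy)propylidene]triphenylphosphorane | CC(C)(C)[Si](C)(C)OCCC=P(c1ccccc1)(c1ccccc1)c1ccccc1 | intermediate (not isolated)
16 | (3Z,7E,11E,15E)-tetraene, C4–OTBS, C24–OPMB, C20–OTBDPS | C/C(=C\CC/C(C)=C/CC/C(C)=C/CC/C(=C/CCO[Si](C)(C)C(C)(C)C)COCc1ccc(OC)cc1)CO[Si](c1ccccc1)(c1ccccc1)C(C)(C)C | intermediate
17 | (3Z,7E,11E,15E)-homoallylic alcohol | C/C(=C\CC/C(C)=C/CC/C(C)=C/CC/C(=C/CCO)COCc1ccc(OC)cc1)CO[Si](c1ccccc1)(c1ccccc1)C(C)(C)C | intermediate
18 | (3Z,7E,11E,15E)-β,γ-unsaturated aldehyde | C/C(=C\CC/C(C)=C/CC/C(C)=C/CC/C(=C/CC=O)COCc1ccc(OC)cc1)CO[Si](c1ccccc1)(c1ccccc1)C(C)(C)C | intermediate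
19 | (S)-4-benzyloxazolidin-2-one | O=C1N[C@@H](Cc2ccccc2)CO1 | starting material
20 | methyl 4-chloro-4-oxobutanoate | COC(=O)CCC(=O)Cl | starting material
21 | lithium salt of 19 | [Li+].O=C1[N-][C@@H](Cc2ccccc2)CO1 | intermediate (not isolated)
22 | methyl 4-[(S)-4-benzyl-2-oxooxazolidin-3-yl]-4-oxobutanoate | COC(=O)CCC(=O)N1[C@@H](Cc2ccccc2)COC1=O | intermediate
23 | (Z)-dibutylboron enolate of 22 | COC(=O)C/C=C(\OB(CCCC)CCCC)N1[C@@H](Cc2ccccc2)COC1=O | intermediate (not isolated)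
24 | dibutylboron aldolate of 25 | C/C(=C\CC/C(C)=C/CC/C(C)=C/CC/C(=C/C[C@@H](OB(CCCC)CCCC)[C@H](CC(=O)OC)C(=O)N1[C@@H](Cc2ccccc2)COC1=O)COCc1ccc(OC)cc1)CO[Si](c1ccccc1)(c1ccccc1)C(C)(C)C | intermediate (not isolated)
25 | methyl (3S,4R)-3-[(S)-4-benzyl-2-oxooxazolidine-3-carbonyl]-4-hydroxy-4-R*-butanoate (syn aldol) | C/C(=C\CC/C(C)=C/CC/C(C)=C/CC/C(=C/C[C@@H](O)[C@H](CC(=O)OC)C(=O)N1[C@@H](Cc2ccccc2)COC1=O)COCc1ccc(OC)cc1)CO[Si](c1ccccc1)(c1ccccc1)C(C)(C)C | intermediate (not isolated)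
26 | (S)-4-benzyl-3-{[(2R,3S)-5-oxo-2-R*-tetrahydrofuran-3-yl]carbonyl}oxazolidin-2-one (trans lactone) | C/C(=C\CC/C(C)=C/CC/C(C)=C/CC/C(=C/C[C@H]1OC(=O)C[C@@H]1C(=O)N1[C@@H](Cc2ccccc2)COC1=O)COCc1ccc(OC)cc1)CO[Si](c1ccccc1)(c1ccccc1)C(C)(C)C | intermediate
27 | (2R,3S)-5-oxo-2-R*-tetrahydrofuran-3-carboperoxoic acid | C/C(=C\CC/C(C)=C/CC/C(C)=C/CC/C(=C/C[C@H]1OC(=O)C[C@@H]1C(=O)OO)COCc1ccc(OC)cc1)CO[Si](c1ccccc1)(c1ccccc1)C(C)(C)C | intermediate (not isolated)
28 | (2R,3S)-5-oxo-2-R*-tetrahydrofuran-3-carboxylic acid | C/C(=C\CC/C(C)=C/CC/C(C)=C/CC/C(=C/C[C@H]1OC(=O)C[C@@H]1C(=O)O)COCc1ccc(OC)cc1)CO[Si](c1ccccc1)(c1ccccc1)C(C)(C)C | intermediate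
29 | isobutyl carbonic mixed anhydride of 28 | C/C(=C\CC/C(C)=C/CC/C(C)=C/CC/C(=C/C[C@H]1OC(=O)C[C@@H]1C(=O)OC(=O)OCC(C)C)COCc1ccc(OC)cc1)CO[Si](c1ccccc1)(c1ccccc1)C(C)(C)C | intermediate (not isolated)
30 | (4R,5R)-4-(hydroxymethyl)-5-R*-dihydrofuran-2(3H)-one | C/C(=C\CC/C(C)=C/CC/C(C)=C/CC/C(=C/C[C@H]1OC(=O)C[C@@H]1CO)COCc1ccc(OC)cc1)CO[Si](c1ccccc1)(c1ccccc1)C(C)(C)C | intermediate
31 | (4R,5R)-4-[(TBSO)methyl]-5-R*-dihydrofuran-2(3H)-one | C/C(=C\CC/C(C)=C/CC/C(C)=C/CC/C(=C/C[C@H]1OC(=O)C[C@@H]1CO[Si](C)(C)C(C)(C)C)COCc1ccc(OC)cc1)CO[Si](c1ccccc1)(c1ccccc1)C(C)(C)C | intermediate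
32 | lithium enolate of 31 | [Li+].C/C(=C\CC/C(C)=C/CC/C(C)=C/CC/C(=C/C[C@H]1OC([O-])=C[C@@H]1CO[Si](C)(C)C(C)(C)C)COCc1ccc(OC)cc1)CO[Si](c1ccccc1)(c1ccccc1)C(C)(C)C | intermediate (not isolated)
33 | (3S,4R,5R)-4-[(TBSO)methyl]-3-(phenylselanyl)-5-R*-dihydrofuran-2(3H)-one | C/C(=C\CC/C(C)=C/CC/C(C)=C/CC/C(=C/C[C@H]1OC(=O)[C@@H]([Se]c2ccccc2)[C@@H]1CO[Si](C)(C)C(C)(C)C)COCc1ccc(OC)cc1)CO[Si](c1ccccc1)(c1ccccc1)C(C)(C)C | intermediate
34 | selenoxide of 33 (mixture at selenium) | C/C(=C\CC/C(C)=C/CC/C(C)=C/CC/C(=C/C[C@H]1OC(=O)[C@@H]([Se](=O)c2ccccc2)[C@@H]1CO[Si](C)(C)C(C)(C)C)COCc1ccc(OC)cc1)CO[Si](c1ccccc1)(c1ccccc1)C(C)(C)C | intermediate (not isolated)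
35 | (R)-4-[(TBSO)methyl]-5-R*-furan-2(5H)-one | C/C(=C\CC/C(C)=C/CC/C(C)=C/CC/C(=C/C[C@H]1OC(=O)C=C1CO[Si](C)(C)C(C)(C)C)COCc1ccc(OC)cc1)CO[Si](c1ccccc1)(c1ccccc1)C(C)(C)C | intermediate
36 | butenolide with free C24–OH, C25–OTBS, C20–OTBDPS | C/C(=C\CC/C(C)=C/CC/C(C)=C/CC/C(=C/C[C@H]1OC(=O)C=C1CO[Si](C)(C)C(C)(C)C)CO)CO[Si](c1ccccc1)(c1ccccc1)C(C)(C)C | intermediate
37 | hippolide F, (R)-5-[(2Z,6E,10E,14E)-16-hydroxy-3-(hydroxymethyl)-7,11,15-trimethylhexadeca-2,6,10,14-tetraen-1-yl]-4-(hydroxymethyl)furan-2(5H)-one | C/C(=C\CC/C(C)=C/CC/C(C)=C/CC/C(=C/C[C@H]1OC(=O)C=C1CO)CO)CO | target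

## Totals and risks
Total step count: 21.
Longest linear sequence: 18 steps (1–5, 7, 8, 10–12, 14–21).

**Step 10 (Wittig).** The risks are incomplete Z-selectivity and enolisation of ketone 12. The fallback locks the geometry in a ring and sets out from ketone 12. DDQ (CH2Cl2/pH 7 buffer) removes the PMB group to give the α-hydroxy ketone F1. Ph3P=C=C=O (toluene, 90 °C; O-acylation then intramolecular Wittig) turns it into the 4-substituted furan-2(5H)-one F2, in which C24 and C5 are necessarily cis. iBu2AlH (1.05 equiv, CH2Cl2, −78 °C) gives the lactol F3. Ph3P=CH2 (THF, −78 °C to rt) opens it to the (Z)-dienol F4. 4-Methoxybenzyl trichloroacetimidate with cat. camphorsulfonic acid gives the dienyl PMB ether F5. 9-BBN followed by NaBO3 hydroborates only the terminal vinyl group, and the sequence comes back to the route at alcohol 17.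

**Step 14 (aldol on the labile β,γ-unsaturated aldehyde).** The risk is that residual amine moves C6=C7 into conjugation before C–C bond formation. The fallback is a catalytic carbonyl allylation run from the alcohol oxidation level. It sets out from alcohol 17, so that 18 is never handled. Alcohol 17 is coupled with 4-vinyl-1,3-dioxolan-2-one under transfer-hydrogenation conditions ([Ir(cod)Cl]2, SEGPHOS, 4-cyano-3-nitrobenzoic acid, K3PO4, THF, 70 °C). The ligand enantiomer is chosen to give 4R and the result is checked by Mosher ester analysis. This gives the anti vinyl 1,3-diol F6. TBSCl/imidazole at −20 °C silylates only the primary hydroxyl to give the mono-silyl ether F7. 9-BBN (2.2 equiv) then NaBO3 gives the 1,4-diol F8. TEMPO/PhI(OAc)2 oxidative lactonisation comes back to the route at lactone 31, with the same trans relationship.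

**Step 18 (α-selenenylation).** The risks are proton exchange leading to bis-selenide and addition of PhSeBr to the polyene. The fallback replaces selenium by a palladium-mediated dehydrogenation and sets out from lactone 31. LiN(iPr)2 and Me3SiCl (THF, −78 °C) give the ketene silyl acetal F9. Pd(OAc)2 (1.0 equiv, MeCN, rt; Saegusa–Ito oxidation) then gives the butenolide directly under base-free conditions. The sequence comes back to the route at 35.

## Further compounds
F1 | step 10 | (5E,9E,13E)-15-(tert-butyldiphenylsilyloxy)-1-hydroxy-6,10,14-trimethylpentadeca-5,9,13-trien-2-one | C/C(=C\CC/C(C)=C/CC/C(C)=C/CCC(=O)CO)CO[Si](c1ccccc1)(c1ccccc1)C(C)(C)C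
F2 | step 10 | 4-[(3E,7E,11E)-13-(tert-butyldiphenylsilyloxy)-4,8,12-trimethyltrideca-3,7,11-trienyl]furan-2(5H)-one | C/C(=C\CC/C(C)=C/CC/C(C)=C/CCC1=CC(=O)OC1)CO[Si](c1ccccc1)(c1ccccc1)C(C)(C)C
F3 | step 10 | corresponding 2,5-dihydrofuran-2-ol (lactol, anomeric mixture) | C/C(=C\CC/C(C)=C/CC/C(C)=C/CCC1=CC(O)OC1)CO[Si](c1ccccc1)(c1ccccc1)C(C)(C)C
F4 | step 10 | (2Z)-2-substituted penta-2,4-dien-1-ol (C24–OH cis to the vinyl group) | C/C(=C\CC/C(C)=C/CC/C(C)=C/CC/C(=C/C=C)CO)CO[Si](c1ccccc1)(c1ccccc1)C(C)(C)C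
F5 | step 10 | PMB ether of F4 | C/C(=C\CC/C(C)=C/CC/C(C)=C/CC/C(=C/C=C)COCc1ccc(OC)cc1)CO[Si](c1ccccc1)(c1ccccc1)C(C)(C)C
F6 | step 14 | anti (R,R)-2-vinyl-1,3-diol, R*–CH(OH)–CH(CH2OH)–CH=CH2 | C/C(=C\CC/C(C)=C/CC/C(C)=C/CC/C(=C/C[C@@H](O)[C@@H](CO)C=C)COCc1ccc(OC)cc1)CO[Si](c1ccccc1)(c1ccccc1)C(C)(C)C
F7 | step 14 | primary TBS ether of F6 | C/C(=C\CC/C(C)=C/CC/C(C)=C/CC/C(=C/C[C@@H](O)[C@@H](CO[Si](C)(C)C(C)(C)C)C=C)COCc1ccc(OC)cc1)CO[Si](c1ccccc1)(c1ccccc1)C(C)(C)C
F8 | step 14 | 1,4-diol from hydroboration of F7 | C/C(=C\CC/C(C)=C/CC/C(C)=C/CC/C(=C/C[C@@H](O)[C@@H](CO[Si](C)(C)C(C)(C)C)CCO)COCc1ccc(OC)cc1)CO[Si](c1ccccc1)(c1ccccc1)C(C)(C)C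
F9 | step 18 | trimethylsilyl ketene acetal of 31 | C/C(=C\CC/C(C)=C/CC/C(C)=C/CC/C(=C/C[C@H]1OC(O[Si](C)(C)C)=C[C@@H]1CO[Si](C)(C)C(C)(C)C)COCc1ccc(OC)cc1)CO[Si](c1ccccc1)(c1ccccc1)C(C)(C)C
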